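In a one-step world, one substrate and one partner go off together at rate k·c(substrate)·c(partner), and what remains at the end is the difference of the two charges. I asked whether these runs fit that world, and where it puts alpha and epsilon.

| setting | Wednesday's | Saturday's | alpha | epsilon |
|---|---|---|---|---|
| substrate | 1 M | 1 M | 1.0 M | 1.0 M |
| partner | 0.25 M | 1 M | 0.500 M | 0.500 M |
| remark | run made earlier | run made earlier |  |  |
| time |  |  | 3.0 d | 5.0 d |

| run | time / d | isomer of the product / % | target / % | second isomer / % | substrate / % |
|---|---|---|---|---|---|
| Wednesday's | 0.250 | 3.0 | 2.9 | 0.3 | 94.5 |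
| Wednesday's | 0.500 | 4.6 | 4.6 | 0.5 | 90.2 |
| Wednesday's | 0.833 | 6.5 | 5.8 | 0.5 | 86.9 |
| Wednesday's | 1.25 | 8.7 | 7.9 | 1.0 | 83.3 |
| Wednesday's | 2.00 | 9.8 | 9.5 | 1.0 | 79.5 |
| Wednesday's | 4.00 | 11.9 | 11.7 | 0.8 | 76.3 |
| Saturday's | 0.625 | 19.0 | 19.1 | 1.1 | 61.3 |
| Saturday's | 1.25 | 27.4 | 26.5 | 1.7 | 44.3 |
| Saturday's | 1.67 | 30.7 | 30.3 | 2.0 | 37.8 |
| Saturday's | 2.50 | 35.3 | 34.1 | 2.6 | 28.6 |
| Saturday's | 3.00 | 36.8 | 36.2 | 2.7 | 24.7 |
| Saturday's | 4.00 | 38.9 | 38.2 | 2.3 | 19.8 |

(each reading ± 0.3 percentage points)

- a reading or a percentage of target counts all its forms, free or not

- which of these there is most of at the end, counted by the substrate in it, alpha (target / isomer of the product / substrate / second isomer)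
- which of these there is most of at the end, counted by the substrate in it, epsilon (target / isomer of the product / substrate / second isomer)
- final amount of the leader among these, as a percentage of the substrate charged, in alpha
- final amount of the leader among these, as a percentage of the substrate charged, in epsilon

By 4.00 d, Wednesday's run had lost 23.7% of its substrate, and its partner charge stood at 25.0% of its substrate charge. So I took one for one, with the partner as limiting reagent, and put alpha's and epsilon's end state at 50.0% substrate. Saturday's equal charges make 1/c(substrate) rise linearly in time, and its last reading gave k = 1.01 /M/d.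

How fast is that end approached? I called 1.98 d the closing time τ: one over k times the charged excess of substrate over partner. A plain exponential in the partner then put alpha at 60.9% substrate.

But c(substrate) stands above the excess throughout, so the partner falls faster than that. The difference c(substrate) − c(partner), however, holds constant, so the ratio r = c(substrate)/c(partner) grows exactly as exp(t/τ) from its charged value, and substrate left is the excess times r/(r − 1). For alpha I reckoned r = 9.13, which gives 56.1%. For epsilon I reckoned 25.1, which gives 52.1%.

Yet k came from one Saturday reading. Wednesday's run gave k nothing, so it could object: its closing time 1.32 d predicts 75.9% substrate, and the reading was 76.3%.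

The leader needs no split of products: the reckoned share reacted, 43.9% in alpha and 47.9% in epsilon, is less than the substrate left.

The forecast also named substrate for alpha and substrate for epsilon, at 56.3% (54.5% to 58%) and 52.1% (50.5% to 54%), “with no sign of reversibility”.

Substrate led in both flasks, at 56.2% in alpha and 52.1% in epsilon.

    substrate + partner → second isomer (k = 0.00133 /M/h)
    substrate + partner → target (k = 0.0201 /M/h)
    substrate + partner → isomer of the product (k = 0.0206 /M/h)
    crystals ⇌ target, rate k4*(cs4 - [target]) while solid is left; crystals form when [target] > cs4 (solubility = 11.0 mM, k = 4.20 /h)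

Alpha also held 19.8% of crystals, counted inside its 21.0% of target, and their forming made no difference to its substrate. Epsilon's ratio puts free partner at 4.14% of its charge, and that flask held 4.2% of its charge unbound. A neighbour of epsilon charged with 0.85 M of partner gets, on my k, a closing time of 6.58 d and a ratio of 2.51 at 5.0 d, which gives 24.9% substrate; that flask ended at 25.0%.

(The data are simulated on assumed constants.)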